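The bond between C4 of ring A (the 4-alkyl-2-aryloxyphenol ring; C4 is para to its oxygen) and the adjacent CH2 of the bridge to ring D (the para-phenylene ring) is the disconnection on which the route rests. That CH2–CH2 bridge is a masked styrene: hydroboration of a 4-vinylphenoxy group on ring D with 9-BBN puts boron on the terminal carbon, and an intramolecular B-alkyl Suzuki–Miyaura coupling with a ring A bromide closes the 19-membered macrocycle in one operation. The precursor is an open tetra-aryl chain (bromide on ring A, vinyl on ring D, three methyl ethers), assembled by two Chan–Lam etherifications and an iodide-selective B-alkyl Suzuki union that builds the ring B–ring C bridge.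

Key step: step 5

Remarks on the chemistry:
- Ring A is the monohydroxylated ring, ring B the meta-disubstituted ring, ring C the catechol ring and ring D the para-disubstituted ring.
- The target has no stereocentre and no stereogenic double bond; the macrocycle is assumed to be conformationally mobile, so no stereocontrol is needed.
- Compounds 1, 2, 4 and 8 are taken to be commercially available.

Step 1
Reactants: 1 5-bromo-2-methoxyphenol; 2 (3-iodophenyl)boronic acid
Product: 3 4-bromo-2-(3-iodophenoxy)-1-methoxybenzene
Conditions: Cu(OAc)2 (0.3 equiv), pyridine, 4 Å MS, CH2Cl2, O2 (1 atm), rt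
Reagents that add atoms: none
Why: Chan–Lam oxidative O-arylation, in which the phenoxide and the aryl group delivered from boron meet on copper and reductively eliminate to the diaryl ether at room temperature, where neither the C–Br nor the C–I bond reacts and the unhindered boronic acid keeps transmetalation fast.

Step 2
Reactants: 4 3-hydroxy-4,5-dimethoxybenzaldehyde
Product: 5 5-ethenyl-2,3-dimethoxyphenol
Conditions: Ph3PCH3Br (1.5 equiv), KOtBu (2.6 equiv), THF, 0 °C to rt; aq. NH4Cl
Reagents that add atoms: methyltriphenylphosphonium bromide, C[P+](c1ccccc1)(c1ccccc1)c1ccccc1.[Br-]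
Why: Wittig methylenation, in which excess base first forms the phenoxide (meta to the aldehyde, so it does not deactivate it by conjugation) and the unstabilized ylide then converts the aldehyde into the terminal alkene.

Step 3
Reactants: 5 5-ethenyl-2,3-dimethoxyphenol; 3 4-bromo-2-(3-iodophenoxy)-1-methoxybenzene
Product: 7 5-[2-[3-(5-bromo-2-methoxyphenoxy)phenyl]ethyl]-2,3-dimethoxyphenol, via bis(9-BBN) adduct 6 (not isolated)
Conditions: 9-BBN (2.3 equiv), THF, 0 °C to rt; then aq. Cs2CO3, 3, Pd(dppf)Cl2 (5 mol%), AsPh3 (5 mol%), DMF, rt
Reagents that add atoms: none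
Why: B-alkyl Suzuki–Miyaura coupling, in which 9-BBN hydroborates the styrene at its terminal carbon (a further equivalent is consumed by the phenol O–H and the resulting B–O bond is hydrolysed by the aqueous base) and, at room temperature, zerovalent palladium inserts into the C–I bond of ring B far faster than into the electron-rich C–Br bond of ring A, so only the ring B–ring C bridge should form.

Step 4
Reactants: 7 5-[2-[3-(5-bromo-2-methoxyphenoxy)phenyl]ethyl]-2,3-dimethoxyphenol; 8 (4-ethenylphenyl)boronic acid
Product: 9 4-bromo-2-[3-[2-[3-(4-ethenylphenoxy)-4,5-dimethoxyphenyl]ethyl]phenoxy]-1-methoxybenzene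
Conditions: Cu(OAc)2 (0.3 equiv), pyridine, 4 Å MS, BHT (cat.), CH2Cl2, O2 (1 atm), rt
Reagents that add atoms: none
Why: Chan–Lam oxidative O-arylation of the guaiacol-type phenol with an unhindered arylboronic acid at room temperature, conditions that should leave the aryl bromide and the styrene untouched.

Step 5
Reactants: 9 4-bromo-2-[3-[2-[3-(4-ethenylphenoxy)-4,5-dimethoxyphenyl]ethyl]phenoxy]-1-methoxybenzene
Product: 11 macrocycle trimethyl ether, via B-alkyl-9-BBN borane 10 (not isolated)
Conditions: 9-BBN (1.2 equiv), THF, rt; then syringe-pump addition to Pd(dppf)Cl2 (15 mol%), AsPh3 (15 mol%), Cs2CO3, DMF/THF/H2O, 60 °C, ca. 1 mM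
Reagents that add atoms: none
Why: 9-BBN adds across the ring D vinyl group with boron on the terminal carbon, the aqueous carbonate turns the B-alkyl borane into a borate, zerovalent palladium inserts into the C4–Br bond of ring A, and intramolecular transmetalation followed by reductive elimination joins ring A C4 to the terminal CH2. The closest known reaction type is the B-alkyl Suzuki–Miyaura macrocyclization used to close cyclophane-type rings at an aryl–CH2 bond. The only ring closed is the 19-membered macrocycle (counted along the shortest path), formed by end-to-end intramolecular sp2–sp3 cross-coupling of the open tetra-aryl chain; no small ring forms. No stereocentre is created. The step needs terminal regioselectivity in the hydroboration, secured by the bulk of 9-BBN on a monosubstituted styrene, and cyclization over oligomerization, secured by slow addition of borane 10 at high dilution and by the two meta-linked diaryl ether hinges and the flexible ring B–ring C bridge that let the chain ends meet. Reduction of the C–Br bond and beta-hydride elimination should be limited by the wide-bite-angle dppf ligand and by the water in the medium, which destroys excess hydride on addition.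

Step 6
Reactants: 11 macrocycle trimethyl ether
Product: 12 target macrocyclic bis(bibenzyl) triol
Conditions: BBr3 (8 equiv), CH2Cl2, −78 °C to rt; H2O quench
Reagents that add atoms: none
Why: Lewis acid-mediated aryl methyl ether cleavage, in which BBr3 coordinates each methoxy oxygen and bromide removes the methyl group as MeBr while the diaryl ether and ArCH2CH2Ar bonds are inert, and hydrolysis on work-up should release the three phenols.

Compound list
1 | 5-bromo-2-methoxyphenol | COc1ccc(Br)cc1O | starting material
2 | (3-iodophenyl)boronic acid | OB(O)c1cccc(I)c1 | starting material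
3 | 4-bromo-2-(3-iodophenoxy)-1-methoxybenzene | COc1ccc(Br)cc1Oc1cccc(I)c1 | intermediate
4 | 3-hydroxy-4,5-dimethoxybenzaldehyde | COc1cc(C=O)cc(O)c1OC | starting material
5 | 5-ethenyl-2,3-dimethoxyphenol | COc1cc(C=C)cc(O)c1OC | intermediate
6 | bis(9-BBN) adduct: 9-[2-[3-(9-borabicyclo[3.3.1]nonan-9-yloxy)-4,5-dimethoxyphenyl]ethyl]-9-borabicyclo[3.3.1]nonane | COc1cc(CCB2C3CCCC2CCC3)cc(OB2C3CCCC2CCC3)c1OC | intermediate
7 | 5-[2-[3-(5-bromo-2-methoxyphenoxy)phenyl]ethyl]-2,3-dimethoxyphenol | COc1ccc(Br)cc1Oc1cccc(CCc2cc(O)c(OC)c(OC)c2)c1 | intermediate
8 | (4-ethenylphenyl)boronic acid | C=Cc1ccc(cc1)B(O)O | starting material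
9 | 4-bromo-2-[3-[2-[3-(4-ethenylphenoxy)-4,5-dimethoxyphenyl]ethyl]phenoxy]-1-methoxybenzene | COc1ccc(Br)cc1Oc1cccc(CCc2cc(Oc3ccc(C=C)cc3)c(OC)c(OC)c2)c1 | intermediate
10 | B-alkyl-9-BBN borane: 9 with the ring D vinyl group converted to CH2CH2–B(9-borabicyclo[3.3.1]nonan-9-yl) | COc1ccc(Br)cc1Oc1cccc(CCc2cc(Oc3ccc(CCB4C5CCCC4CCC5)cc3)c(OC)c(OC)c2)c1 | intermediate
11 | macrocycle trimethyl ether (the target with its three hydroxyls as methyl ethers) | COc1ccc2cc1Oc1cccc(c1)CCc1cc(OC)c(OC)c(c1)Oc1ccc(cc1)CC2 | intermediate
12 | target macrocyclic bis(bibenzyl) triol (no stereocentres) | Oc1ccc2cc1Oc1cccc(c1)CCc1cc(O)c(O)c(c1)Oc1ccc(cc1)CC2 | target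

Total step count: 6
Longest linear sequence: 5 steps (4 → 5 → 7 → 9 → 11 → 12; the branch from 1 is equally long).

Steps most likely to fail

1. Step 5. Intermolecular coupling may outrun ring closure and give oligomers, and the slow oxidative addition into the electron-rich C–Br bond may let protodeboronation or hydrodebromination compete. The fallback sets out from 9 and forms the same ring A C4–carbon bond by an intramolecular Heck reaction (Pd(OAc)2, P(o-tol)3, K2CO3, DMF, 100 °C, high dilution). This should give the E-configured macrocyclic stilbene trimethyl ether F1. Hydrogenation of its C=C bond (H2, Pd/C, EtOAc, rt) comes back to the route at 11.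

2. Step 3. The iodide-over-bromide selectivity may erode, so that coupling also occurs at the ring A bromide. Hydroboration may also stay incomplete because the phenol consumes hydride at an uncertain rate. The fallback sets out from 5 and 3 and joins them by an iodide-selective intermolecular Heck reaction under ligand-free phase-transfer conditions (Pd(OAc)2, Bu4NCl, NaHCO3, DMF, 60 °C). This should give 5-[(E)-2-[3-(5-bromo-2-methoxyphenoxy)phenyl]ethenyl]-2,3-dimethoxyphenol F2. Diimide reduction of the stilbene C=C bond (TsNHNH2, NaOAc, DME/H2O, reflux), which leaves the aryl bromide intact, comes back to the route at 7.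

3. Step 4. O-arylation of the ortho-methoxy phenol may be slow, so that protodeboronation and homocoupling of 8 or polymerization of the styrene take over. The fallback sets out from 7 and uses nucleophilic aromatic substitution on 4-fluorobenzaldehyde (K2CO3, DMF, 110 °C). This should give 4-[5-[2-[3-(5-bromo-2-methoxyphenoxy)phenyl]ethyl]-2,3-dimethoxyphenoxy]benzaldehyde F3. Wittig methylenation (Ph3PCH3Br, KOtBu, THF, 0 °C to rt) comes back to the route at 9.

Further compounds
F1 | step 5 | E-configured macrocyclic stilbene trimethyl ether (11 with the ring A–ring D bridge as CH=CH) | COc1ccc2cc1Oc1cccc(c1)CCc1cc(OC)c(OC)c(c1)Oc1ccc(cc1)/C=C/2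
F2 | step 3 | 5-[(E)-2-[3-(5-bromo-2-methoxyphenoxy)phenyl]ethenyl]-2,3-dimethoxyphenol | COc1ccc(Br)cc1Oc1cccc(/C=C/c2cc(O)c(OC)c(OC)c2)c1
F3 | step 4 | 4-[5-[2-[3-(5-bromo-2-methoxyphenoxy)phenyl]ethyl]-2,3-dimethoxyphenoxy]benzaldehyde | COc1ccc(Br)cc1Oc1cccc(CCc2cc(Oc3ccc(C=O)cc3)c(OC)c(OC)c2)c1
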